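**Plan**
1. Cuts: the C8 tiglate and the C3 silyl ether; then the C8–C9 bond of the ten-membered ring, read as the homoallylic alcohol retron O–C8–C9–C10(C14)=C1, giving a C8 aldehyde and a C1-boryl 2-methylallyl unit; then C1–B (back to a C9 allylic carbonate), C1=C10 (cross-metathesis), C6–C7 and the lactone C–O (aldol, lactonisation), the C4–C5 oxirane, and C2–C3 (allylation).
2. Forward: the oxirane (C4, C5, O) is made first on an acyclic C1–C6 piece, then the γ-lactone (C6, C7, C11, C12, O), then the ten-membered carbocycle by C8–C9 closure, then esterification and desilylation.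
3. Stereochemistry: C3 from reagent-controlled allylboration; C4/C5 from tartrate-controlled epoxidation; C6/C7 from an oxazolidinone syn-aldol; C11 from (R)-methylsuccinic acid; C1–B from a chiral copper catalyst, relayed through a chair to C8 and to the Z C1=C10 geometry.
4. Enabling feature: the C8 carbinol is homoallylic to the Z-trisubstituted C1=C10 alkene inside the ring, and the trans-fused five-membered lactone on C6–C7 fixes the C5–C6–C7–C8 torsion, so that a six-membered B–O–C8–C9–C10–C1 chair can be bridged by the C2–C7 chain.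

Key step: step 15

Remark on locants: germacrane locants of the target are used for atoms throughout (ring C1–C10; C11, C12, C13 on the lactone; C14 methyl on C10; C15 methyl on C4). CIP descriptors in names are those of each compound and can differ from the target's where priorities change (C4 is S while the C3 silyl ether is present).

With the E-configured allylic carbonate 17, the CuOtBu/QuinoxP* catalyst is used as the enantiomer that delivers boron to the Re face of C1 (1R), both antipodes being available.

**Step 1**
Reactants: 1 ethyl (2E)-3-methyl-4-oxobut-2-enoate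
Product: 2 ethyl (2E,4S)-4-hydroxy-3-methylhepta-2,6-dienoate
Conditions: B-allyldiisopinocampheylborane of the (+)-α-pinene series (1.3 equiv), Et2O, −78 °C; then pH 7 buffer, MeOH, 30% H2O2, 0 °C
Reagents that add atoms: B-allyldiisopinocampheylborane, C=CCB([C@@H]1C[C@@H]2C[C@H]([C@H]1C)C2(C)C)[C@@H]1C[C@@H]2C[C@H]([C@H]1C)C2(C)C
Why: Brown allylboration through a closed chair; the (+)-α-pinene-derived reagent should add the allyl group to the Si face of the α-methyl enal carbonyl, setting C3 as S, and the aldehyde reacts much faster than the conjugated ester.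

**Step 2**
Reactants: 2 ethyl (2E,4S)-4-hydroxy-3-methylhepta-2,6-dienoate
Product: 3 ethyl (2E,4S)-3-methyl-4-(triethylsilyloxy)hepta-2,6-dienoate
Conditions: Et3SiCl, imidazole, DMF, 0 °C → rt
Reagents that add atoms: chlorotriethylsilane, CC[Si](Cl)(CC)CC
Why: Standard silylation of a secondary alcohol; the silyl ether removes C3–OH as a directing group for step 4 and is carried to the last step.

**Step 3**
Reactants: 3 ethyl (2E,4S)-3-methyl-4-(triethylsilyloxy)hepta-2,6-dienoate
Product: 4 (2E,4S)-3-methyl-4-(triethylsilyloxy)hepta-2,6-dien-1-ol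
Conditions: iBu2AlH (2.2 equiv), CH2Cl2, −78 °C; Rochelle salt work-up
Reagents that add atoms: none
Why: 1,2-Reduction of the conjugated ester to the E allylic alcohol; the silyl ether and both alkenes should be untouched.

**Step 4**
Reactants: 4 (2E,4S)-3-methyl-4-(triethylsilyloxy)hepta-2,6-dien-1-ol
Product: 5 epoxy alcohol
Conditions: Ti(OiPr)4 (10 mol %), D-(−)-diethyl tartrate (12 mol %), tBuOOH, 4 Å MS, CH2Cl2, −20 °C
Reagents that add atoms: tert-butyl hydroperoxide, CC(C)(C)OO
Why: Sharpless asymmetric epoxidation of an E-trisubstituted primary allylic alcohol; the D-(−)-tartrate complex should deliver oxygen to the face that gives the C4/C5 configuration of the target (threo to the C3 silyl ether) under reagent control, and the terminal alkene is inert.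

**Step 5**
Reactants: 5 epoxy alcohol
Product: 6 epoxy aldehyde
Conditions: TEMPO (10 mol %), PhI(OAc)2, CH2Cl2, rt
Reagents that add atoms: none
Why: Oxoammonium oxidation of the primary alcohol stops at the aldehyde under near-neutral conditions that should not epimerise C5 or open the oxirane.

**Step 6**
Reactants: 7 (R)-methylsuccinic acid
Product: 8 (R)-methylsuccinic anhydride
Conditions: AcCl, reflux
Reagents that add atoms: none
Why: Cyclodehydration of the 1,4-diacid to the five-membered anhydride; the stereocentre is not involved.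

**Step 7**
Reactants: 9 (4S)-4-benzyl-1,3-oxazolidin-2-one; 8 (R)-methylsuccinic anhydride
Product: 10 imide acid
Conditions: nBuLi, THF, −78 °C; then 8, −78 → 0 °C; aq. HCl work-up
Reagents that add atoms: none
Why: N-Acylation of the lithiated oxazolidinone by the cyclic anhydride should occur at the less hindered carbonyl (remote from the methyl group), which puts the imide on the CH2 side and leaves C11 as the α-carbon of the free acid.

**Step 8**
Reactants: 10 imide acid
Product: 11 imide ester
Conditions: Me3SiCHN2, MeOH/toluene, 0 °C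
Reagents that add atoms: (trimethylsilyl)diazomethane, C[Si](C)(C)C=[N+]=[N-]
Why: Base-free O-methylation of the carboxylic acid, so the C11 stereocentre is not at risk.

**Step 9**
Reactants: 11 imide ester; 6 epoxy aldehyde
Product: 13 lactone imide, via aldol adduct 12 (not isolated)
Conditions: 11, Bu2BOTf, iPr2NEt, CH2Cl2, 0 °C; then 6, −78 → 0 °C; pH 7 buffer, MeOH, H2O2; then PPTS (cat.), CH2Cl2, rt
Reagents that add atoms: none
Why: Evans syn-aldol through the Z boron enolate and a Zimmerman–Traxler chair, in which the (S)-benzyl auxiliary sets C7 and C6; the C6 hydroxyl then closes onto the methyl ester to give the trans-4,5-disubstituted γ-lactone, with the C13 methyl already placed by the chiral pool.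

**Step 10**
Reactants: 13 lactone imide
Product: 14 lactone imide enal
Conditions: methacrolein (10 equiv), second-generation Hoveyda–Grubbs catalyst (H2IMes)Cl2Ru=CH(C6H4-2-OiPr) (5 mol %), CH2Cl2, 40 °C
Reagents that add atoms: methacrolein, C=C(C)C=O
Why: Cross-metathesis of the monosubstituted C1 alkene with methacrolein should give the E 2-methyl enal under thermodynamic control, with loss of ethene; the trisubstituted oxirane and the carbonyl groups do not interfere.

**Step 11**
Reactants: 14 lactone imide enal
Product: 15 lactone imide allylic alcohol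
Conditions: NaBH4, CeCl3·7H2O, MeOH/CH2Cl2, −78 °C
Reagents that add atoms: none
Why: Luche 1,2-reduction of the enal; the imide and the lactone should not be reduced at this temperature.

**Step 12**
Reactants: 15 lactone imide allylic alcohol
Product: 16 lactone imide allylic carbonate
Conditions: ClCO2Me, pyridine, CH2Cl2, 0 °C
Reagents that add atoms: methyl chloroformate, COC(=O)Cl
Why: O-Acylation of the primary allylic alcohol gives the methyl carbonate that serves as leaving group in step 14.

**Step 13**
Reactants: 16 lactone imide allylic carbonate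
Product: 17 hydroxymethyl lactone allylic carbonate
Conditions: NaBH4, THF/H2O (3:1), 0 °C → rt
Reagents that add atoms: none
Why: Reductive cleavage of the N-acyloxazolidinone to the C8 primary alcohol; the exocyclic imide carbonyl is more electrophilic than the lactone and the carbonate, and the auxiliary is recovered.

**Step 14**
Reactants: 17 hydroxymethyl lactone allylic carbonate
Product: 18 hydroxymethyl lactone allylboronate
Conditions: B2pin2 (2.5 equiv), CuOtBu (10 mol %), QuinoxP* (10 mol %; ligand antipode chosen for 1R), THF, 0 °C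
Reagents that add atoms: bis(pinacolato)diboron, CC1(C)OB(OC1(C)C)B1OC(C)(C)C(C)(C)O1
Why: Copper-catalysed γ-selective allylic borylation: syn-borylcupration across C1=C10 with boron on C1, then β-elimination of the carbonate, should give the secondary allyl boronate with the C10=C9 methylene, the chiral bisphosphine choosing the Re face of C1 (1R).

**Step 15**
Reactants: 18 hydroxymethyl lactone allylboronate
Product: 21 macrocyclic alcohol, via boronate aldehyde 19 (not isolated), via macrocyclic pinacol borate 20 (not isolated)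
Conditions: Dess–Martin periodinane (1.5 equiv), pyridine, CH2Cl2, 18 added over 10 h (final 1 mM), 0 → 40 °C; pH 7 buffer work-up
Reagents that add atoms: none
Why: Proposed new method: oxidation unmasks the C8 aldehyde next to the secondary allyl pinacol boronate; the carbonyl oxygen binds boron while C9, the CH2 terminus of the C10=C9 alkene, attacks C8 through a six-membered B–O–C8–C9–C10–C1 chair, so the C1–B bond is traded for the C8–C9 bond and the C1=C10 alkene. The closest known reactions are the intermolecular Z-selective allylboration of aldehydes by α-substituted 2-methylallyl pinacol boronates and intramolecular allylborations that close rings with boron outside the ring path; new here is that the tether starts at the boron-bearing carbon, so all three allyl carbons enter the ring. The ten-membered carbocycle closes in an endo, transannular mode: the C2–C7 chain bridges positions 1 and 4 of the chair, which is within reach only with C2 axial on C1 and C7 equatorial on C8, and the trans-fused lactone already fixes the C5–C6–C7–C8 torsion as in the target. The axial C2, also favoured by allylic 1,2-strain with the C14 methyl and by the pinacol methyls, should give the Z C1=C10 alkene, and delivery of C9 from the face of C1 that carries boron should transfer the 1R configuration to 8R, the only new stereocentre. The step needs ring closure to beat intermolecular allylboration, which slow addition at about 1 mM should secure, and the Z chair to beat the E chair, which the tether length and the 2-methyl group should secure.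

**Step 16**
Reactants: 21 macrocyclic alcohol
Product: 22 tiglate silyl ether
Conditions: tigloyl chloride, pyridine, DMAP (cat.), CH2Cl2, 0 °C → rt
Reagents that add atoms: (E)-2-methylbut-2-enoyl chloride, C/C=C(\C)C(=O)Cl
Why: Acylation of the only free hydroxyl (C8); the E geometry of the tiglate is the stable one and should be retained.

**Step 17**
Reactants: 22 tiglate silyl ether
Product: 23 target, CNP0265652.4
Conditions: HF·pyridine, pyridine, THF, 0 °C
Reagents that add atoms: none
Why: Buffered fluoride cleavage of the triethylsilyl ether should leave the oxirane, the lactone and the tiglate intact.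

**Compound list**
1 | ethyl (2E)-3-methyl-4-oxobut-2-enoate | CCOC(=O)/C=C(\C)C=O | starting material
2 | ethyl (2E,4S)-4-hydroxy-3-methylhepta-2,6-dienoate | CCOC(=O)/C=C(\C)[C@@H](O)CC=C | intermediate
3 | ethyl (2E,4S)-3-methyl-4-(triethylsilyloxy)hepta-2,6-dienoate | CCOC(=O)/C=C(\C)[C@@H](O[Si](CC)(CC)CC)CC=C | intermediate
4 | (2E,4S)-3-methyl-4-(triethylsilyloxy)hepta-2,6-dien-1-ol | OC/C=C(\C)[C@@H](O[Si](CC)(CC)CC)CC=C | intermediate
5 | epoxy alcohol: [(2R,3S)-3-methyl-3-[(1S)-1-(triethylsilyloxy)but-3-en-1-yl]oxiran-2-yl]methanol | C=CC[C@H](O[Si](CC)(CC)CC)[C@@]1(C)O[C@@H]1CO | intermediate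
6 | epoxy aldehyde: (2S,3S)-3-methyl-3-[(1S)-1-(triethylsilyloxy)but-3-en-1-yl]oxirane-2-carbaldehyde | C=CC[C@H](O[Si](CC)(CC)CC)[C@@]1(C)O[C@@H]1C=O | intermediate
7 | (R)-methylsuccinic acid, (2R)-2-methylbutanedioic acid | C[C@H](CC(=O)O)C(=O)O | starting material
8 | (R)-methylsuccinic anhydride, (3R)-3-methyloxolane-2,5-dione | C[C@@H]1CC(=O)OC1=O | intermediate
9 | (4S)-4-benzyl-1,3-oxazolidin-2-one | O=C1N[C@@H](Cc2ccccc2)CO1 | starting material
10 | imide acid: (2R)-4-[(4S)-4-benzyl-2-oxo-1,3-oxazolidin-3-yl]-2-methyl-4-oxobutanoic acid | C[C@H](CC(=O)N1[C@@H](Cc2ccccc2)COC1=O)C(=O)O | intermediate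
11 | imide ester: methyl (2R)-4-[(4S)-4-benzyl-2-oxo-1,3-oxazolidin-3-yl]-2-methyl-4-oxobutanoate | C[C@H](CC(=O)N1[C@@H](Cc2ccccc2)COC1=O)C(=O)OC | intermediate
12 | aldol adduct: methyl (2R,3S,4S)-3-[(4S)-4-benzyl-2-oxo-1,3-oxazolidine-3-carbonyl]-4-hydroxy-2-methyl-4-{(2R,3S)-3-methyl-3-[(1S)-1-(triethylsilyloxy)but-3-en-1-yl]oxiran-2-yl}butanoate | C=CC[C@H](O[Si](CC)(CC)CC)[C@@]1(C)O[C@@H]1[C@@H](O)[C@H]([C@@H](C)C(=O)OC)C(=O)N1[C@@H](Cc2ccccc2)COC1=O | intermediate
13 | lactone imide: (4S)-4-benzyl-3-[(2S,3S,4R)-4-methyl-2-{(2R,3S)-3-methyl-3-[(1S)-1-(triethylsilyloxy)but-3-en-1-yl]oxiran-2-yl}-5-oxooxolane-3-carbonyl]-1,3-oxazolidin-2-one | C=CC[C@H](O[Si](CC)(CC)CC)[C@@]1(C)O[C@@H]1[C@H]1OC(=O)[C@H](C)[C@@H]1C(=O)N1[C@@H](Cc2ccccc2)COC1=O | intermediate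
14 | lactone imide enal: 13 with the oxirane side chain changed to (1S,3E)-4-methyl-5-oxo-1-(triethylsilyloxy)pent-3-en-1-yl | O=C/C(C)=C/C[C@H](O[Si](CC)(CC)CC)[C@@]1(C)O[C@@H]1[C@H]1OC(=O)[C@H](C)[C@@H]1C(=O)N1[C@@H](Cc2ccccc2)COC1=O | intermediate
15 | lactone imide allylic alcohol: side chain (1S,3E)-5-hydroxy-4-methyl-1-(triethylsilyloxy)pent-3-en-1-yl | OC/C(C)=C/C[C@H](O[Si](CC)(CC)CC)[C@@]1(C)O[C@@H]1[C@H]1OC(=O)[C@H](C)[C@@H]1C(=O)N1[C@@H](Cc2ccccc2)COC1=O | intermediate
16 | lactone imide allylic carbonate: side chain (1S,3E)-5-(methoxycarbonyloxy)-4-methyl-1-(triethylsilyloxy)pent-3-en-1-yl | COC(=O)OC/C(C)=C/C[C@H](O[Si](CC)(CC)CC)[C@@]1(C)O[C@@H]1[C@H]1OC(=O)[C@H](C)[C@@H]1C(=O)N1[C@@H](Cc2ccccc2)COC1=O | intermediate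
17 | hydroxymethyl lactone allylic carbonate: (3R,4R,5S)-4-(hydroxymethyl)-3-methyl-5-{(2R,3S)-3-[(1S,3E)-5-(methoxycarbonyloxy)-4-methyl-1-(triethylsilyloxy)pent-3-en-1-yl]-3-methyloxiran-2-yl}oxolan-2-one | COC(=O)OC/C(C)=C/C[C@H](O[Si](CC)(CC)CC)[C@@]1(C)O[C@@H]1[C@H]1OC(=O)[C@H](C)[C@@H]1CO | intermediate
18 | hydroxymethyl lactone allylboronate: (3R,4R,5S)-4-(hydroxymethyl)-3-methyl-5-{(2R,3S)-3-methyl-3-[(1S,3R)-4-methyl-3-(4,4,5,5-tetramethyl-1,3,2-dioxaborolan-2-yl)-1-(triethylsilyloxy)pent-4-en-1-yl]oxiran-2-yl}oxolan-2-one | C=C(C)[C@H](B1OC(C)(C)C(C)(C)O1)C[C@H](O[Si](CC)(CC)CC)[C@@]1(C)O[C@@H]1[C@H]1OC(=O)[C@H](C)[C@@H]1CO | intermediate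
19 | boronate aldehyde: (2S,3S,4R)-4-methyl-5-oxo-oxolane-3-carbaldehyde carrying at C2 the same boryl oxiranyl side chain as 18 | C=C(C)[C@H](B1OC(C)(C)C(C)(C)O1)C[C@H](O[Si](CC)(CC)CC)[C@@]1(C)O[C@@H]1[C@H]1OC(=O)[C@H](C)[C@@H]1C=O | intermediate
20 | macrocyclic pinacol borate: 8-O-(4,4,5,5-tetramethyl-1,3,2-dioxaborolan-2-yl) derivative of 21 | CC1(C)OB(O[C@@H]2C/C(C)=C\C[C@H](O[Si](CC)(CC)CC)[C@@]3(C)O[C@@H]3[C@H]3OC(=O)[C@H](C)[C@@H]32)OC1(C)C | intermediate
21 | macrocyclic alcohol: (1(10)Z)-4α,5β-epoxy-8β-hydroxy-3β-(triethylsilyloxy)-11αH-germacr-1(10)-en-12,6α-olide (3S,4S,5R,6S,7R,8R,11R) | O[C@@H]1C/C(C)=C\C[C@H](O[Si](CC)(CC)CC)[C@@]2(C)O[C@@H]2[C@H]2OC(=O)[C@H](C)[C@@H]21 | intermediate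
22 | tiglate silyl ether: 8-O-[(E)-2-methylbut-2-enoyl] derivative of 21 | C/C=C(\C)C(=O)O[C@@H]1C/C(C)=C\C[C@H](O[Si](CC)(CC)CC)[C@@]2(C)O[C@@H]2[C@H]2OC(=O)[C@H](C)[C@@H]21 | intermediate
23 | CNP0265652.4: (1(10)Z)-4α,5β-epoxy-3β-hydroxy-8β-[(E)-2-methylbut-2-enoyloxy]-11αH-germacr-1(10)-en-12,6α-olide (3S,4R,5R,6S,7R,8R,11R) | C/C=C(\C)C(=O)O[C@@H]1C/C(C)=C\C[C@H](O)[C@@]2(C)O[C@@H]2[C@H]2OC(=O)[C@H](C)[C@@H]21 | target

**Count and risks**
Total steps: 17. Longest linear sequence: 14 steps (steps 1–5 and 9–17); steps 6–8 make the second fragment.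

Step 15 (proposed new method). What may go wrong: intermolecular allylboration (oligomer formation) outruns ring closure, or closure runs through the chair with C2 equatorial and gives the E alkene. The fallback uses known chemistry: the C8–C9 bond is made between two molecules and the ring is closed at C1=C10 instead. It sets out from 13. NaBH4 in THF/H2O should give the hydroxymethyl lactone F1, and Dess–Martin oxidation the lactone aldehyde F2. Reagent-controlled 2-methylallylboration with B-(2-methylallyl)diisopinocampheylborane of the (−)-α-pinene series (Re-face attack) should give the 8R homoallylic alcohol F3. Ring-closing metathesis of the C1 vinyl group and the C10 isopropenyl group (second-generation Hoveyda–Grubbs catalyst, toluene, 1 mM, 80 °C) should then close the ten-membered ring as the Z alkene and come back to the route at 21.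

Step 14. What may go wrong: poor facial selectivity of the borylcupration at C1, or protonation of the tertiary alkylcopper before β-elimination. The fallback keeps the allylic carbonate as electrophile and makes C8 the nucleophile, in a palladium-catalysed allylic alkylation of a nitronate that closes the same C8–C9 bond. It sets out from 17. I2, PPh3 and imidazole should give the iodide F4, and NaNO2 in DMSO the nitro compound F5. Pd2(dba)3 with dppe (zerovalent palladium) in THF at 1 mM should ionise the carbonate, the methoxide set free deprotonates the nitroalkane, and attack of the nitronate on the CH2 terminus (C9) of the allyl complex should give the macrocyclic nitro compound F6. An oxidative Nef reaction (K2CO3, then nPr4N[RuO4] with N-methylmorpholine N-oxide) should give the macrocyclic ketone F7, and NaBH4/CeCl3·7H2O at −78 °C, with hydride from the outer face of the ring, should come back to the route at 21. The C8 configuration from this reduction is not secured and would have to be checked.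

Step 9. What may go wrong: opening of the oxirane next to the aldehyde under the boron Lewis acid, or during the acid-catalysed lactonisation. The fallback runs the aldol on the enal and introduces the oxirane afterwards under hydroxyl direction. It sets out from 4. MnO2 should give the enal F8, and the same Evans syn-aldol with 11 the allylic alcohol adduct F9. With mCPBA in CH2Cl2 at 0 °C the free C6 hydroxyl directs the peracid, and allylic 1,3-strain between C6 and the C15 methyl (cis on C4) should favour the threo epoxy alcohol, which is the C5/C6 relation of the target. This comes back to the route at 12, which lactonises to 13.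

**Further compounds**
F1 | step 15 | hydroxymethyl lactone: (3R,4R,5S)-4-(hydroxymethyl)-3-methyl-5-{(2R,3S)-3-methyl-3-[(1S)-1-(triethylsilyloxy)but-3-en-1-yl]oxiran-2-yl}oxolan-2-one | C=CC[C@H](O[Si](CC)(CC)CC)[C@@]1(C)O[C@@H]1[C@H]1OC(=O)[C@H](C)[C@@H]1CO
F2 | step 15 | lactone aldehyde: (2S,3S,4R)-4-methyl-2-{(2R,3S)-3-methyl-3-[(1S)-1-(triethylsilyloxy)but-3-en-1-yl]oxiran-2-yl}-5-oxooxolane-3-carbaldehyde | C=CC[C@H](O[Si](CC)(CC)CC)[C@@]1(C)O[C@@H]1[C@H]1OC(=O)[C@H](C)[C@@H]1C=O
F3 | step 15 | 8R homoallylic alcohol: F1 with the hydroxymethyl group replaced by (1R)-1-hydroxy-3-methylbut-3-en-1-yl | C=CC[C@H](O[Si](CC)(CC)CC)[C@@]1(C)O[C@@H]1[C@H]1OC(=O)[C@H](C)[C@@H]1[C@H](O)CC(C)=C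
F4 | step 14 | iodide: 17 with C8–OH replaced by C8–I | COC(=O)OC/C(C)=C/C[C@H](O[Si](CC)(CC)CC)[C@@]1(C)O[C@@H]1[C@H]1OC(=O)[C@H](C)[C@@H]1CI
F5 | step 14 | nitro compound: 17 with C8–OH replaced by C8–NO2 | COC(=O)OC/C(C)=C/C[C@H](O[Si](CC)(CC)CC)[C@@]1(C)O[C@@H]1[C@H]1OC(=O)[C@H](C)[C@@H]1C[N+](=O)[O-]
F6 | step 14 | macrocyclic nitro compound: 21 with 8-OH replaced by 8-NO2, C8 configuration not fixed | [O-][N+](=O)C1C/C(C)=C\C[C@H](O[Si](CC)(CC)CC)[C@@]2(C)O[C@@H]2[C@H]2OC(=O)[C@H](C)[C@@H]21
F7 | step 14 | macrocyclic ketone: 8-oxo analogue of 21 | O=C1C/C(C)=C\C[C@H](O[Si](CC)(CC)CC)[C@@]2(C)O[C@@H]2[C@H]2OC(=O)[C@H](C)[C@@H]21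
F8 | step 9 | enal: (2E,4S)-3-methyl-4-(triethylsilyloxy)hepta-2,6-dienal | O=C/C=C(\C)[C@@H](O[Si](CC)(CC)CC)CC=C
F9 | step 9 | allylic alcohol adduct: 12 with the C4–C5 oxirane replaced by the E C4=C5 alkene | C=CC[C@H](O[Si](CC)(CC)CC)/C(C)=C/[C@@H](O)[C@H]([C@@H](C)C(=O)OC)C(=O)N1[C@@H](Cc2ccccc2)COC1=O
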